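## Retrosynthetic overview

1. Target 20 ⇒ acyclic lactone 19 by ring-closing metathesis at C1=C10; the ten-membered ring is made last.
2. 19 ⇒ aldehyde 13 + γ-acetoxyallyl bromide 17 (C8–C9 bond; sets C8 and C9 and delivers free 8-OH, 9-OAc and the 14-isovalerate with no protecting groups).
3. Key step: 13 ⇒ 11. The C12–O6 bond of the 6,12-lactone is formed by an oxidation-gated translactonization (8,12-lactone to 6,12-lactone) that also unveils the C8 aldehyde.
4. 11 ⇒ Z-dienal 6 + 3-(bromomethyl)furan-2(5H)-one 9 by asymmetric chromium allylation (C6–C7 bond; sets C6 and C7).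
5. Ring order: butenolide ring (from commercial lactone 7) → γ-lactone re-closed on O6 (step 6) → carbocycle (step 11).

Assumption: germacrane numbering is used in the text (C6/C7 lactone carbons, C8 carbinol, C9 acetoxy carbon, C14 the CH2O-isovalerate carbon), the target being (6R,7R,8S,9R,1(10)Z,4Z); the facial sense of the chromium catalysts (Si face with (S,S)-L in step 5, Re face with (R,R)-L in step 10; L = 3,6-di-tert-butyl-1,8-bis(4-isopropyl-4,5-dihydro-1,3-oxazol-2-yl)-9H-carbazole) is assigned by analogy.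

## Route

Step 1
Reactants: 1 but-2-yn-1-ol
Product: 3 (2Z)-3-iodobut-2-en-1-ol, via cyclic alkenylalanate 2 (not isolated)
Conditions: NaAlH2(OCH2CH2OCH3)2, THF, 0 °C to rt; then I2, −78 °C to 0 °C
Reagents that add atoms: iodine, II
Why: Hydroxyl-directed trans-hydroalumination of the propargylic alcohol places aluminium on C3 inside a five-membered alanate, and iodinolysis of the C–Al bond with retention gives the Z iodide (hydroalumination–iodination).

Step 2
Reactants: 3 (2Z)-3-iodobut-2-en-1-ol; 4 but-3-enylzinc bromide (commercial THF solution, 1.5 equiv)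
Product: 5 (2Z)-3-methylhepta-2,6-dien-1-ol
Conditions: PdCl2(dppf) (3 mol%), THF, 50 °C
Reagents that add atoms: none
Why: Negishi sp2–sp3 cross-coupling proceeds with retention of alkene geometry, so the Z (neryl-type) trisubstituted C4=C5 alkene is fixed here.

Step 3
Reactants: 5 (2Z)-3-methylhepta-2,6-dien-1-ol
Product: 6 (2Z)-3-methylhepta-2,6-dienal
Conditions: PhI(OAc)2, TEMPO (10 mol%), CH2Cl2, rt
Reagents that add atoms: none
Why: Oxoammonium (TEMPO) oxidation of the allylic alcohol is neutral and does not isomerise the Z enal.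

Step 4
Reactants: 7 3-methylideneoxolan-2-one (α-methylene-γ-butyrolactone)
Product: 9 3-(bromomethyl)furan-2(5H)-one, via dibromolactone 8 (not isolated)
Conditions: Br2, CH2Cl2, 0 °C; then Et3N, 0 °C to rt
Reagents that add atoms: bromine, BrBr
Why: Bromine adds across the exocyclic alkene and base-induced E2 loss of HBr (C4–H and the tertiary bromide) gives the conjugated endocyclic butenolide that keeps the allylic CH2Br (bromination–dehydrobromination).

Step 5
Reactants: 6 (2Z)-3-methylhepta-2,6-dienal; 9 3-(bromomethyl)furan-2(5H)-one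
Product: 11 (4R)-4-[(1R,2Z)-1-hydroxy-3-methylhepta-2,6-dien-1-yl]-3-methylideneoxolan-2-one, via trimethylsilyl ether 10 (not isolated)
Conditions: CrCl2 (10 mol%), (S,S)-L (12 mol%), Mn, Me3SiCl, iPr2NEt (cat.), THF, 0 °C to rt; then citric acid, MeOH, 0 °C
Reagents that add atoms: none
Why: Catalytic asymmetric Nozaki–Hiyama–Kishi allylation, in which the ring-locked E-type γ-substituted allyl group on trivalent chromium reacts at C7 through a closed chair transition state to give the anti C6/C7 adduct and the exocyclic methylene, while the chiral tridentate ligand directs attack to the Si face of the enal (6R, hence 7R).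

Step 6
Reactants: 11 (4R)-4-[(1R,2Z)-1-hydroxy-3-methylhepta-2,6-dien-1-yl]-3-methylideneoxolan-2-one
Product: 13 (2R,3S)-2-[(1Z)-2-methylhexa-1,5-dien-1-yl]-4-methylidene-5-oxooxolane-3-carbaldehyde, via primary alcohol 12 (not isolated)
Conditions: [Cu(MeCN)4]OTf (5 mol%), 2,2'-bipyridine (5 mol%), TEMPO (5 mol%), N-methylimidazole (10 mol%), air, MeCN, rt
Reagents that add atoms: none
Why: Proposed new method: oxidation-gated translactonization, in which the copper-bound C6 alkoxide attacks the lactone carbonyl (five-membered transition state) to give reversibly the 6,12-lactone 12 with a free primary C8 alcohol, and the copper/TEMPO couple dehydrogenates only this unhindered primary alkoxide (the secondary allylic alcohol of 11 is inert to it), so the acyl shift is drained irreversibly to the aldehyde whatever the position of the equilibrium and no stereocentre is touched (trans C6/C7 follows from the anti adduct); closest known reaction types are copper/TEMPO aerobic oxidation selective for primary alcohols and base-mediated translactonization of β-(hydroxyalkyl)-γ-butyrolactones.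

Step 7
Reactants: 14 2-methylidenepropane-1,3-diol (3 equiv, excess recovered)
Product: 15 2-(hydroxymethyl)prop-2-en-1-yl 3-methylbutanoate
Conditions: 3-methylbutanoyl chloride (1 equiv), pyridine, CH2Cl2, 0 °C
Reagents that add atoms: 3-methylbutanoyl chloride, CC(C)CC(Cl)=O
Why: Statistical mono-acylation of the symmetrical diol used in excess (nucleophilic acyl substitution) installs the C14 isovalerate at the outset.

Step 8
Reactants: 15 2-(hydroxymethyl)prop-2-en-1-yl 3-methylbutanoate
Product: 16 2-formylprop-2-en-1-yl 3-methylbutanoate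
Conditions: PhI(OAc)2, TEMPO (10 mol%), CH2Cl2, rt
Reagents that add atoms: none
Why: Oxoammonium (TEMPO) oxidation of the remaining allylic alcohol gives the 2-substituted acrolein without touching the ester.

Step 9
Reactants: 16 2-formylprop-2-en-1-yl 3-methylbutanoate
Product: 17 3-acetoxy-2-(bromomethyl)prop-2-en-1-yl 3-methylbutanoate (E/Z mixture)
Conditions: AcBr, ZnCl2 (2 mol%), CH2Cl2, −20 °C to 0 °C
Reagents that add atoms: acetyl bromide, CC(Br)=O
Why: Lewis-acid-catalysed addition of the acyl bromide to the enal with allylic bromide shift (net 1,4-addition) gives the γ-acetoxyallyl bromide, and the E/Z mixture is inconsequential because both isomers converge on the same allylchromium species.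

Step 10
Reactants: 13 (2R,3S)-2-[(1Z)-2-methylhexa-1,5-dien-1-yl]-4-methylidene-5-oxooxolane-3-carbaldehyde; 17 3-acetoxy-2-(bromomethyl)prop-2-en-1-yl 3-methylbutanoate
Product: 19 (1S,2R)-1-hydroxy-1-[(2R,3R)-2-[(1Z)-2-methylhexa-1,5-dien-1-yl]-4-methylidene-5-oxooxolan-3-yl]-3-{[(3-methylbutanoyl)oxy]methyl}but-3-en-2-yl acetate, via trimethylsilyl ether 18 (not isolated)
Conditions: CrCl2 (15 mol%), (R,R)-L (18 mol%), Mn, Me3SiCl, iPr2NEt (cat.), THF, 0 °C; then citric acid, MeOH, 0 °C
Reagents that add atoms: none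
Why: Proposed new method: catalytic enantio- and anti-selective γ-acetoxyallylation with a 2-substituted γ-acetoxyallyl bromide, in which divalent chromium converts 17 into the (E)-γ-acetoxyallyl species on trivalent chromium, a closed chair transition state with pseudo-equatorial OAc gives the anti C8/C9 relationship and the exocyclic C10 methylene, the carbazole-bis(oxazoline) ligand enforces Re-face attack on the aldehyde (8S, hence 9R) over the substrate's own bias, and the acetyl group stays on O9 while O8 is released as the free alcohol; closest known reaction types are chromium-catalysed asymmetric allylation, crotylation and methallylation of aldehydes (Nozaki–Hiyama–Kishi) and chromium-mediated additions of unsubstituted 3-bromopropenyl esters.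

Step 11
Reactants: 19 (1S,2R)-1-hydroxy-1-[(2R,3R)-2-[(1Z)-2-methylhexa-1,5-dien-1-yl]-4-methylidene-5-oxooxolan-3-yl]-3-{[(3-methylbutanoyl)oxy]methyl}but-3-en-2-yl acetate
Product: 20 (3aR,4S,5R,6Z,10Z,11aR)-5-acetoxy-4-hydroxy-10-methyl-3-methylidene-6-{[(3-methylbutanoyl)oxy]methyl}-3a,4,5,8,9,11a-hexahydrocyclodeca[b]furan-2(3H)-one (target)
Conditions: second-generation Grubbs catalyst RuCl2(=CHPh)(H2IMes)(PCy3) (10 mol%), 1,4-benzoquinone (20 mol%), toluene (1 mM), 80 °C
Reagents that add atoms: none
Why: Ring-closing metathesis starts at the only monosubstituted alkene and closes onto the 1,1-disubstituted C10 alkene, the ten-membered ring enforcing the ring-cis (Z) trisubstituted C1=C10 bond, while closure onto the α-methylene lactone would need a bridgehead alkene and does not compete.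

## Compound list

1 | but-2-yn-1-ol | CC#CCO | starting material
2 | sodium cyclic alkenylalanate (five-membered O–Al–C3=C2–C1 ring, two 2-methoxyethoxy groups on Al) | CC1=CCO[Al-]1(OCCOC)OCCOC.[Na+] | intermediate
3 | (2Z)-3-iodobut-2-en-1-ol | OC/C=C(/C)I | intermediate
4 | but-3-enylzinc bromide | C=CCC[Zn]Br | starting material
5 | (2Z)-3-methylhepta-2,6-dien-1-ol | OC/C=C(/C)CCC=C | intermediate
6 | (2Z)-3-methylhepta-2,6-dienal | O=C/C=C(/C)CCC=C | intermediate
7 | 3-methylideneoxolan-2-one | C=C1CCOC1=O | starting material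
8 | 3-bromo-3-(bromomethyl)oxolan-2-one | BrCC1(Br)CCOC1=O | intermediate
9 | 3-(bromomethyl)furan-2(5H)-one | BrCC1=CCOC1=O | intermediate
10 | (4R)-3-methylidene-4-[(1R,2Z)-3-methyl-1-(trimethylsilyloxy)hepta-2,6-dien-1-yl]oxolan-2-one | C=C1C(=O)OC[C@@H]1[C@H](O[Si](C)(C)C)/C=C(/C)CCC=C | intermediate
11 | (4R)-4-[(1R,2Z)-1-hydroxy-3-methylhepta-2,6-dien-1-yl]-3-methylideneoxolan-2-one | C=C1C(=O)OC[C@@H]1[C@H](O)/C=C(/C)CCC=C | intermediate
12 | (4R,5R)-4-(hydroxymethyl)-3-methylidene-5-[(1Z)-2-methylhexa-1,5-dien-1-yl]oxolan-2-one | C=C1C(=O)O[C@H](/C=C(/C)CCC=C)[C@H]1CO | intermediate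
13 | (2R,3S)-2-[(1Z)-2-methylhexa-1,5-dien-1-yl]-4-methylidene-5-oxooxolane-3-carbaldehyde | C=C1C(=O)O[C@H](/C=C(/C)CCC=C)[C@H]1C=O | intermediate
14 | 2-methylidenepropane-1,3-diol | C=C(CO)CO | starting material
15 | 2-(hydroxymethyl)prop-2-en-1-yl 3-methylbutanoate | C=C(CO)COC(=O)CC(C)C | intermediate
16 | 2-formylprop-2-en-1-yl 3-methylbutanoate | C=C(C=O)COC(=O)CC(C)C | intermediate
17 | 3-acetoxy-2-(bromomethyl)prop-2-en-1-yl 3-methylbutanoate (E/Z mixture) | CC(=O)OC=C(CBr)COC(=O)CC(C)C | intermediate
18 | 8-O-trimethylsilyl ether of 19 | C=C1C(=O)O[C@H](/C=C(/C)CCC=C)[C@H]1[C@H](O[Si](C)(C)C)[C@H](OC(C)=O)C(=C)COC(=O)CC(C)C | intermediate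
19 | (1S,2R)-1-hydroxy-1-[(2R,3R)-2-[(1Z)-2-methylhexa-1,5-dien-1-yl]-4-methylidene-5-oxooxolan-3-yl]-3-{[(3-methylbutanoyl)oxy]methyl}but-3-en-2-yl acetate | C=C1C(=O)O[C@H](/C=C(/C)CCC=C)[C@H]1[C@H](O)[C@H](OC(C)=O)C(=C)COC(=O)CC(C)C | intermediate
20 | (3aR,4S,5R,6Z,10Z,11aR)-5-acetoxy-4-hydroxy-10-methyl-3-methylidene-6-{[(3-methylbutanoyl)oxy]methyl}-3a,4,5,8,9,11a-hexahydrocyclodeca[b]furan-2(3H)-one | C=C1C(=O)O[C@@H]2/C=C(/C)CC/C=C(/COC(=O)CC(C)C)[C@@H](OC(C)=O)[C@@H](O)[C@@H]12 | target

## Step count and risks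

Total steps: 11. Longest linear sequence: 7 (steps 1, 2, 3, 5, 6, 10, 11).

The three steps most likely to fail:

Step 6 (proposed new method). The acyl shift may be slow under the mild oxidation conditions, or the product aldehyde may isomerise into conjugation. The fallback uses known chemistry, sets out from 11 and comes back at 13. Catalytic DBU in toluene at 40 °C equilibrates 11 to the γ-substituted lactone 12, which should be the more stable isomer and is now isolated. Dess–Martin periodinane with NaHCO3 in CH2Cl2 then oxidises 12 to 13. This fallback makes no compound outside the list (F0).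

Step 10 (proposed new method). The 2-substituted γ-acetoxyallyl bromide is untested, and the catalyst may have to override the intrinsic facial bias of the α-branched aldehyde. The fallback uses known chemistry, sets out from 13 and comes back at 19.
- (S)-Proline-catalysed anti-aldol addition of 2,2-dimethyl-1,3-dioxan-5-one to 13 gives (4S)-4-{(S)-hydroxy[(2R,3R)-2-[(1Z)-2-methylhexa-1,5-dien-1-yl]-4-methylidene-5-oxooxolan-3-yl]methyl}-2,2-dimethyl-1,3-dioxan-5-one F1. The secondary amine may add reversibly to the α-methylene lactone, which would tie up catalyst.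
- Methylenation of the ketone with Zn/CH2Br2/TiCl4 gives the 5-methylidene-1,3-dioxane F2.
- Aqueous acetic acid removes the acetonide to give (4R,5R)-4-[(1S,2R)-1,2-dihydroxy-3-(hydroxymethyl)but-3-en-1-yl]-3-methylidene-5-[(1Z)-2-methylhexa-1,5-dien-1-yl]oxolan-2-one F3.
- 3-Methylbutanoyl chloride with 2,4,6-collidine at −78 °C acylates the primary hydroxyl to give the diol monoester F4.
- Selective acetylation of the less hindered allylic 9-hydroxyl (Ac2O, 2,4,6-collidine, −40 °C) gives 19; the 8-OH/9-OH selectivity of this last acylation is the weak point of the fallback.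

Step 11. Ten-membered ring closure onto a hindered 1,1-disubstituted alkene may give dimers or no reaction. The fallback closes the ring at C8–C9 instead, sets out from 13 (with enal 16) and comes back at 20.
- Cross-metathesis of 13 with excess 16 (second-generation Grubbs catalyst) gives the dialdehyde (2E,6Z)-2-formyl-7-[(2R,3S)-3-formyl-4-methylidene-5-oxooxolan-2-yl]-6-methylhepta-2,6-dien-1-yl 3-methylbutanoate F5.
- High-dilution CrCl2/Me3SiCl reductive cross-pinacol-type coupling then forms the C8–C9 bond through a γ-siloxyallylchromium species and generates the C1=C10 alkene inside the ring. After mild acidic work-up this gives the macrocyclic diol (3aR,4S,5R,6Z,10Z,11aR)-4,5-dihydroxy-10-methyl-3-methylidene-6-{[(3-methylbutanoyl)oxy]methyl}-3a,4,5,8,9,11a-hexahydrocyclodeca[b]furan-2(3H)-one F6. The facial outcome of this macrocyclisation is not predictable in advance.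
- Selective acetylation of the allylic 9-hydroxyl gives 20.

## Further compounds

F0 | step 6 | none | none
F1 | step 10 | (4S)-4-{(S)-hydroxy[(2R,3R)-2-[(1Z)-2-methylhexa-1,5-dien-1-yl]-4-methylidene-5-oxooxolan-3-yl]methyl}-2,2-dimethyl-1,3-dioxan-5-one | C=C1C(=O)O[C@H](/C=C(/C)CCC=C)[C@H]1[C@H](O)[C@@H]2OC(C)(C)OCC2=O
F2 | step 10 | (4R,5R)-4-{(S)-hydroxy[(4R)-2,2-dimethyl-5-methylidene-1,3-dioxan-4-yl]methyl}-3-methylidene-5-[(1Z)-2-methylhexa-1,5-dien-1-yl]oxolan-2-one | C=C1C(=O)O[C@H](/C=C(/C)CCC=C)[C@H]1[C@H](O)[C@@H]2OC(C)(C)OCC2=C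
F3 | step 10 | (4R,5R)-4-[(1S,2R)-1,2-dihydroxy-3-(hydroxymethyl)but-3-en-1-yl]-3-methylidene-5-[(1Z)-2-methylhexa-1,5-dien-1-yl]oxolan-2-one | C=C1C(=O)O[C@H](/C=C(/C)CCC=C)[C@H]1[C@H](O)[C@H](O)C(=C)CO
F4 | step 10 | (3R,4S)-3,4-dihydroxy-2-methylidene-4-[(2R,3R)-2-[(1Z)-2-methylhexa-1,5-dien-1-yl]-4-methylidene-5-oxooxolan-3-yl]butyl 3-methylbutanoate | C=C1C(=O)O[C@H](/C=C(/C)CCC=C)[C@H]1[C@H](O)[C@H](O)C(=C)COC(=O)CC(C)C
F5 | step 11 | (2E,6Z)-2-formyl-7-[(2R,3S)-3-formyl-4-methylidene-5-oxooxolan-2-yl]-6-methylhepta-2,6-dien-1-yl 3-methylbutanoate | C=C1C(=O)O[C@H](/C=C(/C)CC/C=C(/C=O)COC(=O)CC(C)C)[C@H]1C=O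
F6 | step 11 | (3aR,4S,5R,6Z,10Z,11aR)-4,5-dihydroxy-10-methyl-3-methylidene-6-{[(3-methylbutanoyl)oxy]methyl}-3a,4,5,8,9,11a-hexahydrocyclodeca[b]furan-2(3H)-one | C=C1C(=O)O[C@@H]2/C=C(/C)CC/C=C(/COC(=O)CC(C)C)[C@@H](O)[C@@H](O)[C@@H]12
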